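The north-east flask carries 1.20 equivalents of coupling partner on starting material, yet after 5.00 h its target reads 31% of the starting material charged.

common to all: starting material 0.20 M; free catalyst 1.1 mM

| flask | second substrate | coupling partner | temperature | remark | time |
|---|---|---|---|---|---|
| north-east | 0.20 M | 0.24 M | 5 °C | the very flask that is asked about, followed so far |  |
| south-west | 0.13 M | 0.24 M | −10 °C | run made earlier |  |
| flask | 0.200 M | 0.240 M | 5 °C |  | 8.0 h |

| run | time / h | target / % | starting material / % |
|---|---|---|---|
| north-east | 0.667 | 16 | 84 |
| north-east | 1.50 | 28 | 74 |
| north-east | 3.00 | 30 | 72 |
| north-east | 5.00 | 31 | 69 |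
| south-west | 3.00 | 31 | 70 |
| south-west | 6.00 | 44 | 55 |
| south-west | 8.00 | 54 | 46 |
| south-west | 12.0 | 57 | 41 |

(each reading ± 2 percentage points)

- removed target is counted in
- steps under discussion: starting material + free catalyst <-> catalyst intermediate A; coupling partner + catalyst intermediate A -> free catalyst + target; second substrate + free catalyst <-> catalyst intermediate B; coupling partner + catalyst intermediate B -> free catalyst + second product; coupling partner -> decomposed reagent
- additions bring no volume worth counting

- beta: at 8.0 h raise the temperature by 15 K, then wait 8.0 h
- theta: at 8.0 h add free catalyst, 50.0% of the amount charged, then wait 8.0 h
- gamma: change nothing and wait 8.0 h more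
- delta: at 8.0 h add coupling partner, 100% of the amount charged, then wait 8.0 h
- alpha: at 8.0 h take out 90% of the target then present, then wait 8.0 h

- target, in percent of the starting material first charged, at 8.0 h
- the remedy with the largest gain of target, or "none" below 2 percentage points (beta / theta / gamma / delta / alpha / none)
- target present, with what was taken out counted in, in percent of the starting material first charged, after theta
- target present, with what was taken out counted in, in percent of the starting material first charged, after gamma

Is the flask still running? Between 3.00 h and 5.00 h the target moved 1 percentage point on a scatter of 2 points, so I read a plateau, with starting material at 69% of its charge.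

Is the catalyst dead, then? In the steps under discussion it only passes between free catalyst and the catalyst intermediates, so I turn to the coupling partner, which these steps use up.

What happens to one molecule of coupling partner? It stands at a fork: with catalyst intermediate A it forms target, with catalyst intermediate B it forms second product, and by itself it forms decomposed reagent. The plateau gives 25.8% as the capture share, the fraction of the charged coupling partner that ends as target, a selectivity counted on the coupling partner.

Isn't that just the plateau rewritten? Not quite: each branch is first order in coupling partner, so with the catalyst intermediates and the starting material held at their levels, the share does not depend on the amount charged. Nor is it a stoichiometric number: the colder south-west run, with less second substrate, reached 47.5% on the same charge of coupling partner, more than the north-east flask.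

And the options? If the plateau means the coupling partner has left, then waiting, catalyst and warmth find no partner to act on, and target stands in no reverse step, so taking it out frees no route. A fresh charge at the same share gives 31 points, though it meets 69% of the starting material, so I read that figure as high. I commit to delta, with target near 31% at 8.0 h and after theta and gamma.

The forecast gives 31% now, 31.5% after theta, 31% after gamma, and delta as best: “Only fresh coupling partner restarts the reaction”.

The flask gives 29.8%, 29.8% after theta, 29.8% after gamma, and delta as best.

    starting material + free catalyst ⇌ catalyst intermediate A (K = 13.2 M⁻¹, k = 1010 M⁻¹ h⁻¹, Ea = 45.0 kJ mol⁻¹, ΔH = −50.0 kJ mol⁻¹)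
    coupling partner + catalyst intermediate A → free catalyst + target (k = 667 M⁻¹ h⁻¹, Ea = 47.0 kJ mol⁻¹)
    second substrate + free catalyst ⇌ catalyst intermediate B (K = 3.00 M⁻¹, k = 499 M⁻¹ h⁻¹, Ea = 37.0 kJ mol⁻¹, ΔH = −15.0 kJ mol⁻¹)
    coupling partner + catalyst intermediate B → free catalyst + second product (k = 532 M⁻¹ h⁻¹, Ea = 49.0 kJ mol⁻¹)
    coupling partner → decomposed reagent (k = 0.893 h⁻¹, Ea = 90.0 kJ mol⁻¹)
    (constants at 5 °C)

At 8.00 h the flask holds 0% of its coupling partner, the limiting reagent here, and 70% of its starting material. Delta gains 25 points against the reckoned 31 points, so the second charge has a capture share of 21.0%. A neighbouring flask, the same but charged with 0.60 M of coupling partner, reckons at 25.8% to 77.5% target. It gives 56.4% at 8.00 h, with 0% of its coupling partner and 43.4% of its starting material left, a capture share of 18.8%.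

The numbers in the tables stem from a simulated flask on assumed constants.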